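**Strategy.** Atoms are numbered 1–34 along the target SMILES. The route rests on cutting C14–C15 in the seven-membered ether ring (O20–C17–C15–C14–C13–C11–C21). Ring-closing metathesis closes the trans-fused 2,2-dimethyloxepene onto the cyclohexanone in one operation. It exploits the tertiary ether carbon C17, pre-installed as a 1,1-dimethylallyl ether on O20, and the allyl arm on quaternary C11. Its precursor is (2R,3S)-2-allyl-2-methyl-3-(2-methylbut-3-en-2-yloxy)cyclohexanone, with the ether trans to allyl. The oxepene ketone is then elaborated at C15, C24 and C10 and joined at C8–C9 to a cis-decalin vinyl bromide by B-alkyl Suzuki coupling.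

Key step: step 8

Remark 1: monoreduction of dione 3 (yeast or hydride) is taken to place the hydroxyl cis to allyl, as recorded for the yeast reduction, so the trans O20/C13 relationship is built by transposing the two ring oxygens (steps 2, 3, 6, 7) and not by one reduction.
Remark 2: the catalyst antipode in step 14 is assumed to follow the facial model known for cyclohexenone; if the other enantiomer forms, the (R)-catalyst is used.

Step 1
Reactants: 1 2-methylcyclohexane-1,3-dione; 2 allyl bromide
Product: 3 2-allyl-2-methylcyclohexane-1,3-dione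
Conditions: 1 M NaOH (aq), Bu4NI (cat.), rt
Reagents that add atoms: none
Why: C-alkylation of the soft 1,3-dione enolate with allyl bromide in water, which disfavours O-allylation, gives the achiral 2,2-disubstituted dione with no stereocentre.

Step 2
Reactants: 3 2-allyl-2-methylcyclohexane-1,3-dione
Product: 4 (2S,3S)-2-allyl-3-hydroxy-2-methylcyclohexan-1-one (hydroxyl cis to allyl)
Conditions: baker's yeast, sucrose, H2O, 30 °C
Reagents that add atoms: none
Why: Enzymatic desymmetrisation (baker's-yeast reduction of a 2,2-disubstituted cyclohexane-1,3-dione) reduces one enantiotopic carbonyl to the (S)-carbinol cis to allyl and so fixes quaternary C11; this carbinol carbon is the future C10 and is re-oxidised in step 7.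

Step 3
Reactants: 4 (2S,3S)-2-allyl-3-hydroxy-2-methylcyclohexan-1-one
Product: 5 (1S,2R,3S)-2-allyl-3-hydroxy-2-methylcyclohexyl acetate (acetoxy cis to allyl; new hydroxyl trans to allyl, cis to methyl)
Conditions: MeCHO (6 equiv), SmI2 (0.2 equiv), THF, −10 °C
Reagents that add atoms: acetaldehyde, CC=O
Why: Evans–Tishchenko reduction, in which the samarium hemiacetal of the hydroxyl (axial in the reacting chair) transfers hydride across the ring to the ketone, so the new carbinol C21 is anti to the old oxygen, hence trans to allyl and cis to methyl, while the old hydroxyl is left as its acetate.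

Step 4
Reactants: 6 2-methylbut-3-en-2-ol
Product: 7 2-methylbut-3-en-2-yl 2,2,2-trichloroacetimidate
Conditions: Cl3CCN, DBU (0.1 equiv), CH2Cl2, 0 °C; used cold without storage
Reagents that add atoms: trichloroacetonitrile, N#CC(Cl)(Cl)Cl
Why: Base-catalysed addition of the tertiary allylic alcohol to the nitrile (imidate formation), kept cold so that the [3,3] shift to the allylic amide does not set in.

Step 5
Reactants: 5 (1S,2R,3S)-2-allyl-3-hydroxy-2-methylcyclohexyl acetate; 7 2-methylbut-3-en-2-yl 2,2,2-trichloroacetimidate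
Product: 8 (1S,2R,3S)-2-allyl-2-methyl-3-[(2-methylbut-3-en-2-yl)oxy]cyclohexyl acetate
Conditions: TfOH (5 mol %), cyclohexane–CH2Cl2 2:1, −30 → 0 °C
Reagents that add atoms: none
Why: Acid-catalysed trichloroacetimidate etherification, in which the imidate ionises to the 1,1-dimethylallyl cation and the free C21 hydroxyl captures it at the tertiary terminus under kinetic control in a non-polar medium; the C21–O bond is untouched, so its configuration is retained.

Step 6
Reactants: 8 (1S,2R,3S)-2-allyl-2-methyl-3-[(2-methylbut-3-en-2-yl)oxy]cyclohexyl acetate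
Product: 9 (1S,2S,3S)-2-allyl-2-methyl-3-[(2-methylbut-3-en-2-yl)oxy]cyclohexan-1-ol
Conditions: K2CO3, MeOH, rt
Reagents that add atoms: none
Why: Base-catalysed transesterification (methanolysis) removes the acetate, and the tertiary ether and both alkenes are inert to carbonate.

Step 7
Reactants: 9 (1S,2S,3S)-2-allyl-2-methyl-3-[(2-methylbut-3-en-2-yl)oxy]cyclohexan-1-ol
Product: 10 (2R,3S)-2-allyl-2-methyl-3-[(2-methylbut-3-en-2-yl)oxy]cyclohexan-1-one
Conditions: Dess–Martin periodinane, NaHCO3, CH2Cl2, rt
Reagents that add atoms: none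
Why: Dess–Martin oxidation of the secondary alcohol under bicarbonate buffer, mild enough for the acid-labile tertiary allylic ether, restores the C10 ketone and erases the auxiliary carbinol centre.

Step 8
Reactants: 10 (2R,3S)-2-allyl-2-methyl-3-[(2-methylbut-3-en-2-yl)oxy]cyclohexan-1-one
Product: 11 (5aR,9aS)-2,2,5a-trimethyl-5,5a,7,8,9,9a-hexahydro-1-benzoxepin-6(2H)-one (trans-fused)
Conditions: second-generation Grubbs catalyst (5 mol %), CH2Cl2 (0.005 M), 40 °C
Reagents that add atoms: none
Why: Ring-closing olefin metathesis by the Chauvin mechanism: the ruthenium benzylidene exchanges first with the less hindered allyl terminus on C11, the new alkylidene adds intramolecularly to the 1,1-dimethylallyl ether alkene through a metallacyclobutane, and cycloreversion forms C14=C15 while the two terminal CH2 groups leave as ethylene. The closest known reaction type is metathesis of allyl/1,1-dimethylallyl ether dienes to 2,2-dimethyl-2,5-dihydrooxepines fused to carbocycles. The one ring closed is the seven-membered oxepene O20–C17–C15=C14–C13–C11–C21, made by joining two terminal alkenes whose tether already holds the trans C11–C21 relationship, so the bicycle is trans-fused by construction. No stereocentre is created, and C11 and C21 pass unchanged from 10. The step needs cyclisation to outrun acyclic cross-metathesis and oligomerisation although both alkenes are encumbered; the gem-dimethyl group at C17 (Thorpe–Ingold effect), the diequatorial placing of the two arms in the chair with axial C11 methyl, and high dilution secure this. The ketone, the tertiary ether and the quaternary centre are inert to the carbene.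

Step 9
Reactants: 11 (5aR,9aS)-2,2,5a-trimethyl-5,5a,7,8,9,9a-hexahydro-1-benzoxepin-6(2H)-one
Product: 12 3,4-epoxide of 11 (C14–C15 oxirane, either face)
Conditions: DMDO, acetone, 0 °C
Reagents that add atoms: dimethyldioxirane, CC1(C)OO1
Why: Electrophilic epoxidation of the cis-disubstituted oxepene with a dioxirane, which does not cause Baeyer–Villiger oxidation of the ketone; either epoxide face serves because C14 and C15 lose their stereochemistry later.

Step 10
Reactants: 12 3,4-epoxide of 11
Product: 13 3,4-epoxy-2,2,5a,7-tetramethyloctahydro-1-benzoxepin-6-one (C24 methyl, either epimer)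
Conditions: LDA, THF, −78 °C; MeI, −78 → −20 °C
Reagents that add atoms: iodomethane, CI
Why: The lithium enolate can form only toward C24 because C11 is quaternary, and SN2 methylation follows; the epoxide survives at low temperature and the C24 configuration is planarised again in step 11.

Step 11
Reactants: 13 3,4-epoxy-2,2,5a,7-tetramethyloctahydro-1-benzoxepin-6-one
Product: 14 3,4-epoxy-7-hydroxy-2,2,5a,7-tetramethyloctahydro-1-benzoxepin-6-one (C24: hydroxyl equatorial, trans to C11 methyl; methyl axial)
Conditions: KHMDS, THF, −78 °C; 2-(phenylsulfonyl)-3-phenyloxaziridine, −78 °C; aq. NH4Cl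
Reagents that add atoms: 2-(phenylsulfonyl)-3-phenyloxaziridine, O=S(=O)(N1OC1c1ccccc1)c1ccccc1
Why: Enolate hydroxylation with a sulfonyloxaziridine, in which the oxidant reaches C24 of the tetrasubstituted potassium enolate on the face opposite the axial C11 methyl (1,3-diaxial blocking), giving the tertiary alcohol with equatorial hydroxyl and axial methyl as in the target.

Step 12
Reactants: 14 3,4-epoxy-7-hydroxy-2,2,5a,7-tetramethyloctahydro-1-benzoxepin-6-one
Product: 16 3,4-epoxy-2,2,5a,7-tetramethyl-6-methylenedecahydro-1-benzoxepin-7-ol, via β-hydroxysilane 15 (not isolated)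
Conditions: TMSCH2Li (3 equiv), THF, −78 → 0 °C; aq. NH4Cl; then KH, THF, 0 °C → rt
Reagents that add atoms: (trimethylsilyl)methyllithium, [Li]C[Si](C)(C)C
Why: Peterson olefination, in which the small, strongly nucleophilic silylmethyllithium adds to a ketone that has no α-hydrogen and cannot enolise, and the potassium alkoxide then eliminates silanolate in a syn fashion to give the exocyclic methylene (C9).

Step 13
Reactants: 16 3,4-epoxy-2,2,5a,7-tetramethyl-6-methylenedecahydro-1-benzoxepin-7-ol
Product: 17 2,2,5a,7-tetramethyl-6-methylenedecahydro-1-benzoxepine-3,7-diol (C15 carbinol, either epimer)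
Conditions: LiEt3BH, THF, 0 → 50 °C; H2O
Reagents that add atoms: none
Why: SN2 opening of the epoxide by the trialkylborohydride at C14, the carbon remote from quaternary C17 and its β-oxygen, gives the C15 secondary alcohol, while the exocyclic alkene and the tertiary alkoxide are inert.

Step 14
Reactants: 18 4,4-dimethylcyclohex-2-en-1-one; 19 isoprene
Product: 20 (4aR,8aS)-4,4,6-trimethyl-3,4,4a,5,8,8a-hexahydronaphthalen-1(2H)-one (cis-fused)
Conditions: (S)-o-tolyl-oxazaborolidinium triflimide from diphenylprolinol (20 mol %), CH2Cl2, −20 °C → rt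
Reagents that add atoms: none
Why: Catalytic enantioselective Diels–Alder reaction of a 2-cycloalkenone activated by a chiral oxazaborolidinium Lewis acid: suprafacial addition makes the C5/C6 ring fusion cis, the catalyst selects the enone face, and the 'para' rule places the methyl on C2.

Step 15
Reactants: 20 (4aR,8aS)-4,4,6-trimethyl-3,4,4a,5,8,8a-hexahydronaphthalen-1(2H)-one
Product: 21 5-hydroxy-4,4,6-trimethyl-3,4,4a,5,8,8a-hexahydronaphthalen-1(2H)-one (allylic alcohol at C7, either epimer)
Conditions: SeO2 (0.5 equiv), t-BuOOH, CH2Cl2, rt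
Reagents that add atoms: selenium dioxide, O=[Se]=O (oxygen donor, reoxidised by tert-butyl hydroperoxide, CC(C)(C)OO)
Why: Selenium dioxide allylic oxidation (ene reaction, then [2,3]-sigmatropic shift) functionalises the ring CH2 on the more substituted alkene carbon, that is C7, and leaves the double bond at C2=C3.

Step 16
Reactants: 21 5-hydroxy-4,4,6-trimethyl-3,4,4a,5,8,8a-hexahydronaphthalen-1(2H)-one
Product: 22 5-hydroxy-4,4,6-trimethyloctahydronaphthalen-1(2H)-one (C2–H cis to H5 and H6)
Conditions: H2 (1 atm), 5% Rh/Al2O3, EtOAc, rt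
Reagents that add atoms: none
Why: Heterogeneous hydrogenation of the trisubstituted alkene from the convex face of the cis-fused bicycle (the face of H5 and H6) sets C2 with its methyl on the concave face, and rhodium avoids allylic C–O hydrogenolysis and ketone reduction.

Step 17
Reactants: 22 5-hydroxy-4,4,6-trimethyloctahydronaphthalen-1(2H)-one
Product: 23 2,8,8-trimethyl-5-methylidenedecahydronaphthalen-1-ol
Conditions: Zn, CH2Br2, TiCl4, THF/CH2Cl2, 0 °C → rt
Reagents that add atoms: dibromomethane, BrCBr
Why: Takai–Lombardo methylenation with the non-basic zinc/titanium methylene reagent converts the C32 ketone without enolising C5, so the cis ring fusion is kept, and it tolerates the free hydroxyl.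

Step 18
Reactants: 23 2,8,8-trimethyl-5-methylidenedecahydronaphthalen-1-ol
Product: 24 spiro-epoxide of 23 (oxirane oxygen cis to H5)
Conditions: mCPBA, NaHCO3, CH2Cl2, 0 °C
Reagents that add atoms: 3-chloroperoxybenzoic acid, OOC(=O)c1cccc(Cl)c1
Why: Prilezhaev epoxidation of the 1,1-disubstituted alkene from the convex face, away from ring A on the concave side, places the epoxide oxygen cis to H5.

Step 19
Reactants: 24 spiro-epoxide of 23
Product: 25 2,5,8,8-tetramethyldecahydronaphthalene-1,5-diol (C32: hydroxyl cis to H5, methyl on the concave face)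
Conditions: LiEt3BH, THF, 0 °C → rt; H2O
Reagents that add atoms: none
Why: Hydride opens the spiro-epoxide at its CH2 terminus (SN2), so the C32–O bond and its configuration are kept and the tertiary carbinol has its hydroxyl cis to H5.

Step 20
Reactants: 25 2,5,8,8-tetramethyldecahydronaphthalene-1,5-diol
Product: 26 5-hydroxy-2,5,8,8-tetramethyloctahydronaphthalen-1(2H)-one
Conditions: Dess–Martin periodinane, NaHCO3, CH2Cl2, rt
Reagents that add atoms: none
Why: Dess–Martin oxidation turns the only secondary alcohol into the C7 ketone under neutral conditions that should not epimerise C2 or C6, and the tertiary alcohol cannot be oxidised.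

Step 21
Reactants: 26 5-hydroxy-2,5,8,8-tetramethyloctahydronaphthalen-1(2H)-one
Product: 27 (E)-5-(bromomethylidene)-1,4,4,6-tetramethyldecahydronaphthalen-1-ol (bromine syn to C2)
Conditions: Ph3P+CH2Br Br−, NaHMDS (excess), THF, −60 °C → rt
Reagents that add atoms: (bromomethyl)triphenylphosphonium bromide, BrC[P+](c1ccccc1)(c1ccccc1)c1ccccc1.[Br-]
Why: Wittig bromomethylenation, in which the bromine is placed syn to the smaller α-carbon C2 and away from C6 with its neighbouring quaternary C27, the (E) outcome known for hindered ring-fusion ketones of the hydrindanone type.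

Step 22
Reactants: 17 2,2,5a,7-tetramethyl-6-methylenedecahydro-1-benzoxepine-3,7-diol; 27 (E)-5-(bromomethylidene)-1,4,4,6-tetramethyldecahydronaphthalen-1-ol
Product: 29 C15 alcohol of the target (15-dihydro target), via B-alkyl-9-BBN borane 28 (not isolated)
Conditions: 9-BBN (excess), THF, rt → 50 °C; then 27, Pd(dppf)Cl2 (10 mol %), AsPh3, Cs2CO3, DMF/THF/H2O, 50 °C
Reagents that add atoms: none
Why: 9-BBN adds to the exocyclic methylene from the face opposite the two flanking axial methyls on C11 and C24, which sets C10 with the C9 arm equatorial, and B-alkyl Suzuki–Miyaura coupling with the vinyl bromide then forms C8–C9 with retention of the alkene geometry.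

Step 23
Reactants: 29 C15 alcohol of the target
Product: 30 target, CNP0232921.1
Conditions: Dess–Martin periodinane, NaHCO3, CH2Cl2, 0 °C → rt
Reagents that add atoms: none
Why: Dess–Martin oxidation of the single secondary alcohol (C15) gives the oxepanone, and the two tertiary alcohols and the trisubstituted alkene are unaffected.

**Compound list**

1 | 2-methylcyclohexane-1,3-dione | CC1C(=O)CCCC1=O | starting material
2 | allyl bromide | C=CCBr | starting material
3 | 2-allyl-2-methylcyclohexane-1,3-dione | C=CCC1(C)C(=O)CCCC1=O | intermediate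
4 | (2S,3S)-2-allyl-3-hydroxy-2-methylcyclohexan-1-one (hydroxyl cis to allyl) | C=CC[C@@]1(C)[C@@H](O)CCCC1=O | intermediate
5 | (1S,2R,3S)-2-allyl-3-hydroxy-2-methylcyclohexyl acetate (acetoxy cis, hydroxyl trans to allyl) | C=CC[C@@]1(C)[C@@H](OC(C)=O)CCC[C@@H]1O | intermediate
6 | 2-methylbut-3-en-2-ol | CC(C)(O)C=C | starting material
7 | 2-methylbut-3-en-2-yl 2,2,2-trichloroacetimidate | C=CC(C)(C)OC(=N)C(Cl)(Cl)Cl | intermediate
8 | (1S,2R,3S)-2-allyl-2-methyl-3-[(2-methylbut-3-en-2-yl)oxy]cyclohexyl acetate | C=CC[C@@]1(C)[C@@H](OC(C)=O)CCC[C@@H]1OC(C)(C)C=C | intermediate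
9 | (1S,2S,3S)-2-allyl-2-methyl-3-[(2-methylbut-3-en-2-yl)oxy]cyclohexan-1-ol | C=CC[C@@]1(C)[C@@H](O)CCC[C@@H]1OC(C)(C)C=C | intermediate
10 | (2R,3S)-2-allyl-2-methyl-3-[(2-methylbut-3-en-2-yl)oxy]cyclohexan-1-one (key-step precursor) | C=CC[C@]1(C)[C@@H](OC(C)(C)C=C)CCCC1=O | intermediate
11 | (5aR,9aS)-2,2,5a-trimethyl-5,5a,7,8,9,9a-hexahydro-1-benzoxepin-6(2H)-one (trans-fused; key-step product) | O=C1CCC[C@@H]2OC(C)(C)C=CC[C@@]12C | intermediate
12 | 3,4-epoxy-2,2,5a-trimethyloctahydro-1-benzoxepin-6-one (trans-fused; epoxide on either face) | O=C1CCC[C@@H]2OC(C)(C)C3OC3C[C@@]12C | intermediate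
13 | 3,4-epoxy-2,2,5a,7-tetramethyloctahydro-1-benzoxepin-6-one (C24 either epimer) | CC1CC[C@@H]2OC(C)(C)C3OC3C[C@@]2(C)C1=O | intermediate
14 | 3,4-epoxy-7-hydroxy-2,2,5a,7-tetramethyloctahydro-1-benzoxepin-6-one (7-OH trans to 5a-methyl) | C[C@]1(O)CC[C@@H]2OC(C)(C)C3OC3C[C@@]2(C)C1=O | intermediate
15 | 3,4-epoxy-2,2,5a,7-tetramethyl-6-[(trimethylsilyl)methyl]decahydro-1-benzoxepine-6,7-diol | C[C@]1(O)CC[C@@H]2OC(C)(C)C3OC3C[C@@]2(C)C1(O)C[Si](C)(C)C | intermediate (not isolated)
16 | 3,4-epoxy-2,2,5a,7-tetramethyl-6-methylenedecahydro-1-benzoxepin-7-ol | C[C@]1(O)CC[C@@H]2OC(C)(C)C3OC3C[C@@]2(C)C1=C | intermediate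
17 | 2,2,5a,7-tetramethyl-6-methylenedecahydro-1-benzoxepine-3,7-diol (C15 either epimer) | C[C@]1(O)CC[C@@H]2OC(C)(C)C(O)CC[C@@]2(C)C1=C | intermediate
18 | 4,4-dimethylcyclohex-2-en-1-one | CC1(C)CCC(=O)C=C1 | starting material
19 | isoprene | C=CC(C)=C | starting material
20 | (4aR,8aS)-4,4,6-trimethyl-3,4,4a,5,8,8a-hexahydronaphthalen-1(2H)-one (cis-fused) | CC1=CC[C@H]2[C@@H](C1)C(C)(C)CCC2=O | intermediate
21 | 5-hydroxy-4,4,6-trimethyl-3,4,4a,5,8,8a-hexahydronaphthalen-1(2H)-one (cis-fused; carbinol either epimer) | CC1=CC[C@H]2[C@@H](C1O)C(C)(C)CCC2=O | intermediate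
22 | 5-hydroxy-4,4,6-trimethyloctahydronaphthalen-1(2H)-one (cis-fused; 6-methyl trans to H4a) | C[C@@H]1CC[C@H]2[C@@H](C1O)C(C)(C)CCC2=O | intermediate
23 | 2,8,8-trimethyl-5-methylidenedecahydronaphthalen-1-ol (cis-fused) | C[C@@H]1CC[C@H]2[C@@H](C1O)C(C)(C)CCC2=C | intermediate
24 | spiro-epoxide of 23 (oxirane oxygen cis to the adjacent ring-fusion hydrogen) | C[C@@H]1CC[C@H]2[C@@H](C1O)C(C)(C)CC[C@@]23CO3 | intermediate
25 | 2,5,8,8-tetramethyldecahydronaphthalene-1,5-diol (cis-fused; 5-OH cis to H4a) | C[C@@H]1CC[C@H]2[C@@H](C1O)C(C)(C)CC[C@]2(C)O | intermediate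
26 | 5-hydroxy-2,5,8,8-tetramethyloctahydronaphthalen-1(2H)-one (cis-fused) | C[C@@H]1CC[C@H]2[C@@H](C1=O)C(C)(C)CC[C@]2(C)O | intermediate
27 | (E)-5-(bromomethylidene)-1,4,4,6-tetramethyldecahydronaphthalen-1-ol (cis-fused; Br syn to C6 of the decalin) | C[C@@H]1CC[C@H]2[C@@H](/C1=C/Br)C(C)(C)CC[C@]2(C)O | intermediate
28 | B-alkyl-9-BBN borane from 17 (boron on C9; drawn with free hydroxyls) | C[C@]1(O)CC[C@@H]2OC(C)(C)C(O)CC[C@@]2(C)[C@@H]1CB3C4CCCC3CCC4 | intermediate (not isolated)
29 | C15 alcohol of the target (C15 either epimer) | C[C@@H]1CC[C@H]2[C@@H](/C1=C/C[C@H]1[C@]3(C)CCC(O)C(C)(C)O[C@H]3CC[C@]1(C)O)C(C)(C)CC[C@]2(C)O | intermediate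
30 | CNP0232921.1 | C[C@@H]1CC[C@H]2[C@@H](/C1=C/C[C@H]1[C@]3(C)CCC(=O)C(C)(C)O[C@H]3CC[C@]1(C)O)C(C)(C)CC[C@]2(C)O | target

**Step count.** 23 steps in total. The longest linear sequence is 14 steps (1–3, 5–13, 22, 23, from dione 1); the decalin branch is 8 steps (14–21) before the coupling.

**Three steps most likely to fail**

Step 5 (tertiary ether formation). The dimethylallyl cation may be captured at its primary end or lose a proton to isoprene, the imidate may rearrange by [3,3] shift to the allylic amide, or the neopentyl hydroxyl may react too slowly. The fallback sets out from 5. Commercial 2-methylbut-3-yn-2-ol is converted (Cl3CCN, DBU) into 2-methylbut-3-yn-2-yl 2,2,2-trichloroacetimidate F1, which has no sigmatropic escape route. Under the same acid catalysis its propargylic cation is attacked at the tertiary carbon to give the 1,1-dimethylpropargyl ether acetate F2. Semi-hydrogenation over Lindlar catalyst (H2, quinoline, stopped after one equivalent) turns the alkyne into the vinyl group and returns to the route at 8.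

Step 22 (fragment coupling). Transmetalation from the β-branched, neopentyl-like alkylborane and oxidative addition to the hindered trisubstituted vinyl bromide may both be slow, so that protodeboronation or reduction of the bromide wins; hydroboration of the crowded methylene may also stall. The fallback sets out from 17. Hydroboration as in step 22 (borane 28) followed by NaOH/H2O2 gives the primary C9 alcohol F3. Selective iodination of the primary hydroxyl (I2, PPh3, imidazole) gives the primary iodide F4. Nickel-catalysed reductive cross-electrophile coupling of F4 with 27 (NiBr2·glyme, 4,4'-di-tert-butyl-2,2'-bipyridine, Zn, DMA) returns to the route at 29.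

Step 3 (directed reduction with differentiation of the two oxygens). Samarium may fail to bridge the hemiacetal and the ring carbonyl, so that intramolecular hydride transfer is slow and acetaldehyde self-condensation consumes the reagent; the acetyl group may also scramble. The fallback sets out from 4. Hydroxyl-directed reduction with Me4NBH(OAc)3 (Evans–Saksena, MeCN/AcOH, −20 °C) gives the trans-diol F5. Iodoetherification (I2, NaHCO3, MeCN, 0 °C) engages the hydroxyl cis to allyl and gives the cis-fused iodo ether F6, leaving the hydroxyl trans to allyl free. Etherification with 7 as in step 5 gives the tertiary allyl ether F7. Zinc dust (NH4Cl, EtOH, reflux) reopens the iodo ether, restoring the allyl group and the C10 hydroxyl, and returns to the route at 9.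

**Further compounds**

F1 | step 5 | 2-methylbut-3-yn-2-yl 2,2,2-trichloroacetimidate | C#CC(C)(C)OC(=N)C(Cl)(Cl)Cl
F2 | step 5 | (1S,2R,3S)-2-allyl-2-methyl-3-[(2-methylbut-3-yn-2-yl)oxy]cyclohexyl acetate | C=CC[C@@]1(C)[C@@H](OC(C)=O)CCC[C@@H]1OC(C)(C)C#C
F3 | step 22 | 6-(hydroxymethyl)-2,2,5a,7-tetramethyldecahydro-1-benzoxepine-3,7-diol (C10 as in the target) | C[C@]1(O)CC[C@@H]2OC(C)(C)C(O)CC[C@@]2(C)[C@@H]1CO
F4 | step 22 | 6-(iodomethyl)-2,2,5a,7-tetramethyldecahydro-1-benzoxepine-3,7-diol | C[C@]1(O)CC[C@@H]2OC(C)(C)C(O)CC[C@@]2(C)[C@@H]1CI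
F5 | step 3 | (1S,3S)-2-allyl-2-methylcyclohexane-1,3-diol (trans) | C=CCC1(C)[C@@H](O)CCC[C@@H]1O
F6 | step 3 | 2-(iodomethyl)-3a-methyloctahydro-1-benzofuran-4-ol (cis-fused; hydroxyl trans to C3) | ICC1C[C@@]2(C)[C@@H](O1)CCC[C@@H]2O
F7 | step 3 | 2-(iodomethyl)-3a-methyl-4-[(2-methylbut-3-en-2-yl)oxy]octahydro-1-benzofuran | ICC1C[C@@]2(C)[C@@H](O1)CCC[C@@H]2OC(C)(C)C=C
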